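**Retrosynthetic overview**
1. Target 16 ⇒ acetylation and desilylation ⇒ TBS-protected α-methoxy-γ-pyrone 14 ⇒ regioselective O-methylation of 4-hydroxy-2-pyranone 12.
2. The only ring, the pyranone, is closed by lactonisation of the 3,5-diketo ester 11 (ring O–C(=O) bond).
3. Key C–C disconnection: the bond between the chain-bearing ring carbon and its methyl-bearing neighbour, made by intermolecular aldol addition of the dianion of methyl 2-methyl-3-oxopentanoate 8 to aldehyde 7, followed by oxidation.
4. Aldehyde 7 ⇐ ozonolysis of the TBS ether of (S)-tridec-12-en-2-ol 4 ⇐ copper-catalysed opening of (S)-propylene oxide 2 (source of the single stereocentre) by the Grignard reagent of 10-bromodec-1-ene 1.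

Assumption: the stereocentre in the given SMILES is (S) (O > chain CH2 > CH3 > H), and 1, 2 and 8 are taken as purchasable.

**Route**

Step 1
Reactants: 1 10-bromodec-1-ene; 2 (S)-propylene oxide [(S)-2-methyloxirane]
Product: 4 (S)-tridec-12-en-2-ol, via dec-9-enylmagnesium bromide 3 (not isolated)
Conditions: Mg, THF, 40 °C; then CuI (10 mol %), 2 (1.5 equiv), THF, −30 → 0 °C; 1 M HCl quench
Reagents that add atoms: none
Why: Copper-catalysed Grignard ring-opening (SN2) of the epoxide occurs at the unsubstituted CH2 terminus, so the C–O stereocentre of (S)-propylene oxide is untouched and appears as (S) in the product.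

Step 2
Reactants: 4 (S)-tridec-12-en-2-ol
Product: 5 (S)-tert-butyldimethyl(tridec-12-en-2-yloxy)silane
Conditions: TBSCl (1.2 equiv), imidazole (2.5 equiv), DMF, rt
Reagents that add atoms: tert-butyldimethylsilyl chloride (TBSCl), CC(C)(C)[Si](C)(C)Cl
Why: Standard imidazole-promoted O-silylation of a secondary alcohol masks the OH against the strongly basic aldol step and leaves the stereocentre untouched.

Step 3
Reactants: 5 (S)-tert-butyldimethyl(tridec-12-en-2-yloxy)silane
Product: 7 (S)-11-(tert-butyldimethylsilyloxy)dodecanal, via 3-[(10S)-10-(tert-butyldimethylsilyloxy)undecyl]-1,2,4-trioxolane 6 (not isolated)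
Conditions: O3, CH2Cl2, −78 °C; then PPh3 (1.2 equiv), −78 °C → rt
Reagents that add atoms: ozone, [O-][O+]=O
Why: Ozonolysis with reductive work-up cleaves the only alkene to the aldehyde, losing the terminal CH2 as formaldehyde, while the silyl ether is inert.

Step 4
Reactants: 7 (S)-11-(tert-butyldimethylsilyloxy)dodecanal; 8 methyl 2-methyl-3-oxopentanoate
Product: 10 methyl (15S)-15-(tert-butyldimethylsilyloxy)-5-hydroxy-2,4-dimethyl-3-oxohexadecanoate (diastereomer mixture at C2/C4/C5), via lithium sodium 2,4-dianion of methyl 2-methyl-3-oxopentanoate 9 (not isolated)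
Conditions: 8 (1.5 equiv), NaH, THF, 0 °C; n-BuLi, 0 °C; then 7, −78 °C, 30 min; AcOH quench at −78 °C
Reagents that add atoms: none
Why: In this Weiler dianion aldol addition the more nucleophilic γ-carbanion adds to the aldehyde at −78 °C, and the three new stereocentres form unselectively, which does not matter because all become sp2 later.

Step 5
Reactants: 10 methyl (15S)-15-(tert-butyldimethylsilyloxy)-5-hydroxy-2,4-dimethyl-3-oxohexadecanoate
Product: 11 methyl (15S)-15-(tert-butyldimethylsilyloxy)-2,4-dimethyl-3,5-dioxohexadecanoate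
Conditions: Dess–Martin periodinane (1.5 equiv), CH2Cl2, 0 °C → rt
Reagents that add atoms: none
Why: Dess–Martin oxidation converts the β-hydroxy ketone into the 1,3-diketone under near-neutral conditions, avoiding retro-aldol cleavage and leaving the TBS ether intact.

Step 6
Reactants: 11 methyl (15S)-15-(tert-butyldimethylsilyloxy)-2,4-dimethyl-3,5-dioxohexadecanoate
Product: 12 6-[(10S)-10-(tert-butyldimethylsilyloxy)undecyl]-4-hydroxy-3,5-dimethyl-2H-pyran-2-one
Conditions: DBU (2 equiv), toluene, 60 °C; then 10% aq. citric acid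
Reagents that add atoms: none
Why: DBU-promoted enol lactonisation (intramolecular O-acylation of the C5 enolate by the methyl ester) expels methanol and is driven by formation of the stabilised hydroxypyranone anion.

Step 7
Reactants: 12 6-[(10S)-10-(tert-butyldimethylsilyloxy)undecyl]-4-hydroxy-3,5-dimethyl-2H-pyran-2-one
Product: 14 2-[(10S)-10-(tert-butyldimethylsilyloxy)undecyl]-6-methoxy-3,5-dimethyl-4H-pyran-4-one, via 6-[(10S)-10-(tert-butyldimethylsilyloxy)undecyl]-4-hydroxy-2-methoxy-3,5-dimethylpyrylium triflate 13 (not isolated)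
Conditions: MeOTf (1.3 equiv), CH2Cl2, 0 °C → rt; then sat. aq. NaHCO3
Reagents that add atoms: methyl trifluoromethanesulfonate (MeOTf), COS(=O)(=O)C(F)(F)F
Why: Base-free regioselective O-methylation with a hard electrophile occurs at the most nucleophilic lactone carbonyl oxygen to give the aromatic hydroxypyrylium salt, which loses its OH proton on work-up to give the α-methoxy-γ-pyrone.

Step 8
Reactants: 14 2-[(10S)-10-(tert-butyldimethylsilyloxy)undecyl]-6-methoxy-3,5-dimethyl-4H-pyran-4-one
Product: 15 2-[(10S)-10-hydroxyundecyl]-6-methoxy-3,5-dimethyl-4H-pyran-4-one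
Conditions: HF·pyridine, pyridine, THF, 0 °C → rt
Reagents that add atoms: none
Why: Fluoride-mediated desilylation, driven by Si–F bond formation under pyridine-buffered conditions, frees the secondary alcohol without touching the vinylogous ester or the stereocentre.

Step 9
Reactants: 15 2-[(10S)-10-hydroxyundecyl]-6-methoxy-3,5-dimethyl-4H-pyran-4-one
Product: 16 (2S)-11-(6-methoxy-3,5-dimethyl-4-oxo-4H-pyran-2-yl)undecan-2-yl acetate
Conditions: Ac2O (2 equiv), pyridine, DMAP (cat.), CH2Cl2, rt
Reagents that add atoms: acetic anhydride, CC(=O)OC(C)=O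
Why: DMAP-catalysed O-acylation of the secondary alcohol proceeds with retention at carbon, so the (S) centre set in step 1 is delivered unchanged.

**Compound list**
1 | 10-bromodec-1-ene | C=CCCCCCCCCBr | starting material
2 | (S)-propylene oxide | C[C@H]1CO1 | starting material
3 | dec-9-enylmagnesium bromide | C=CCCCCCCCC[Mg]Br | intermediate
4 | (S)-tridec-12-en-2-ol | C=CCCCCCCCCC[C@H](C)O | intermediate
5 | (S)-tert-butyldimethyl(tridec-12-en-2-yloxy)silane | C=CCCCCCCCCC[C@H](C)O[Si](C)(C)C(C)(C)C | intermediate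
6 | 3-[(10S)-10-(tert-butyldimethylsilyloxy)undecyl]-1,2,4-trioxolane (ozonide, epimer mixture at ring carbon) | C1OC(CCCCCCCCC[C@H](C)O[Si](C)(C)C(C)(C)C)OO1 | intermediate
7 | (S)-11-(tert-butyldimethylsilyloxy)dodecanal | O=CCCCCCCCCC[C@H](C)O[Si](C)(C)C(C)(C)C | intermediate
8 | methyl 2-methyl-3-oxopentanoate | CCC(=O)C(C)C(=O)OC | starting material
9 | lithium sodium 2,4-dianion of methyl 2-methyl-3-oxopentanoate | C[CH-]C(=O)[C-](C)C(=O)OC.[Li+].[Na+] | intermediate
10 | methyl (15S)-15-(tert-butyldimethylsilyloxy)-5-hydroxy-2,4-dimethyl-3-oxohexadecanoate (mixture at C2, C4, C5) | COC(=O)C(C)C(=O)C(C)C(O)CCCCCCCCC[C@H](C)O[Si](C)(C)C(C)(C)C | intermediate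
11 | methyl (15S)-15-(tert-butyldimethylsilyloxy)-2,4-dimethyl-3,5-dioxohexadecanoate | COC(=O)C(C)C(=O)C(C)C(=O)CCCCCCCCC[C@H](C)O[Si](C)(C)C(C)(C)C | intermediate
12 | 6-[(10S)-10-(tert-butyldimethylsilyloxy)undecyl]-4-hydroxy-3,5-dimethyl-2H-pyran-2-one | Cc1c(O)c(C)c(CCCCCCCCC[C@H](C)O[Si](C)(C)C(C)(C)C)oc1=O | intermediate
13 | 6-[(10S)-10-(tert-butyldimethylsilyloxy)undecyl]-4-hydroxy-2-methoxy-3,5-dimethylpyrylium trifluoromethanesulfonate | COc1[o+]c(CCCCCCCCC[C@H](C)O[Si](C)(C)C(C)(C)C)c(C)c(O)c1C.[O-]S(=O)(=O)C(F)(F)F | intermediate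
14 | 2-[(10S)-10-(tert-butyldimethylsilyloxy)undecyl]-6-methoxy-3,5-dimethyl-4H-pyran-4-one | COc1oc(CCCCCCCCC[C@H](C)O[Si](C)(C)C(C)(C)C)c(C)c(=O)c1C | intermediate
15 | 2-[(10S)-10-hydroxyundecyl]-6-methoxy-3,5-dimethyl-4H-pyran-4-one | COc1oc(CCCCCCCCC[C@H](C)O)c(C)c(=O)c1C | intermediate
16 | (2S)-11-(6-methoxy-3,5-dimethyl-4-oxo-4H-pyran-2-yl)undecan-2-yl acetate | COc1oc(CCCCCCCCC[C@H](C)OC(C)=O)c(C)c(=O)c1C | target

**Summary**
Total step count: 9. Longest linear sequence: 9 steps (1 → 16); fragments 2 and 8 are used as purchased.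

**Three steps most likely to fail, with fallbacks**

Step 4 (dianion aldol). The risks are incomplete dianion formation, enolisation of the aldehyde and retro-aldol loss on work-up. The fallback replaces the aldol/oxidation pair by a Claisen-type acylation; it sets out from 7 and comes back at 11. Pinnick oxidation of 7 (NaClO2, NaH2PO4, 2-methyl-2-butene, t-BuOH/H2O) gives (11S)-11-(tert-butyldimethylsilyloxy)dodecanoic acid F1. Coupling with MeNHOMe·HCl (EDC·HCl, Et3N, CH2Cl2) gives (11S)-11-(tert-butyldimethylsilyloxy)-N-methoxy-N-methyldodecanamide F2. Acylation of dianion 9 with F2 (THF, −78 → 0 °C) then gives diketo ester 11 directly, the chelated tetrahedral adduct preventing over-addition, so 10 and step 5 are bypassed.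

Step 7 (regioselective methylation), the riskiest step. The risks are competing 4-O-methylation to the isomeric 4-methoxy-2-pyranone, and partial loss of the TBS group to the acidic pyrylium triflate followed by methylation of the freed alcohol. The fallback avoids both the hydroxypyranone and any methylating agent; it sets out from 11 and comes back at 14. Diketo ester 11 is cyclodehydrated directly with Ph3P/CCl4 in THF at rt: the C5 enol is activated as its oxyphosphonium and displaced by the ester carbonyl oxygen, and loss of a proton then gives the 2-methoxy-4-pyranone 14 in one operation. This bypasses 12 and 13 and makes no new compound (F0).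

Step 8 (desilylation on the methoxypyranone). The risk is acid- or fluoride-induced loss of the vinylogous methyl ester (demethylation back to a hydroxypyranone). The fallback changes the protecting-group order so that the acetate is in place before the methoxypyranone exists; it sets out from 12 and comes back at 16. Aqueous HF in MeCN on 12 gives 4-hydroxy-6-[(10S)-10-hydroxyundecyl]-3,5-dimethyl-2H-pyran-2-one F3. Ac2O/pyridine/DMAP gives (2S)-11-(4-acetoxy-3,5-dimethyl-2-oxo-2H-pyran-6-yl)undecan-2-yl acetate F4. Brief NaHCO3/MeOH at 0 °C cleaves only the activated enol acetate to give (2S)-11-(4-hydroxy-3,5-dimethyl-2-oxo-2H-pyran-6-yl)undecan-2-yl acetate F5. MeOTf in CH2Cl2, to which the acetate is inert, forms 6-[(10S)-10-acetoxyundecyl]-4-hydroxy-2-methoxy-3,5-dimethylpyrylium trifluoromethanesulfonate F6, which on NaHCO3 work-up gives 16 directly.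

**Further compounds**
F1 | step 4 | (11S)-11-(tert-butyldimethylsilyloxy)dodecanoic acid | OC(=O)CCCCCCCCC[C@H](C)O[Si](C)(C)C(C)(C)C
F2 | step 4 | (11S)-11-(tert-butyldimethylsilyloxy)-N-methoxy-N-methyldodecanamide | CON(C)C(=O)CCCCCCCCC[C@H](C)O[Si](C)(C)C(C)(C)C
F0 | step 7 | none | none
F3 | step 8 | 4-hydroxy-6-[(10S)-10-hydroxyundecyl]-3,5-dimethyl-2H-pyran-2-one | Cc1c(O)c(C)c(CCCCCCCCC[C@H](C)O)oc1=O
F4 | step 8 | (2S)-11-(4-acetoxy-3,5-dimethyl-2-oxo-2H-pyran-6-yl)undecan-2-yl acetate | Cc1c(OC(C)=O)c(C)c(CCCCCCCCC[C@H](C)OC(C)=O)oc1=O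
F5 | step 8 | (2S)-11-(4-hydroxy-3,5-dimethyl-2-oxo-2H-pyran-6-yl)undecan-2-yl acetate | Cc1c(O)c(C)c(CCCCCCCCC[C@H](C)OC(C)=O)oc1=O
F6 | step 8 | 6-[(10S)-10-acetoxyundecyl]-4-hydroxy-2-methoxy-3,5-dimethylpyrylium trifluoromethanesulfonate | COc1[o+]c(CCCCCCCCC[C@H](C)OC(C)=O)c(C)c(O)c1C.[O-]S(=O)(=O)C(F)(F)F
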